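**Retrosynthetic overview**
1. Endgame: acid deprotection (four catechol acetonides, two tert-butyl esters) of 20, which comes from 19 by radical removal of a blocking bromine.
2. Key disconnection: the C3–C(=O) bond of the dihydronaphthalene. 19 comes from (arylmethylidene)cyclopropane 17 and the alkoxycarbonyl radical released from N-phthalimidoyl oxalate 18; the same operation opens the three-membered ring and closes the six-membered carbocycle (C1–C8a), setting C1.
3. Enabling feature: the exocyclic C=C on the cyclopropane carbon that lies between ring CH(CO2R) and ring CH(Ar). Radical attack at that ring carbon gives an α-aryl cyclopropylcarbinyl radical, the ring bond to the CH(Ar) carbon breaks, and the benzodioxole C–H ortho to oxygen (the other ortho site carries Br) accepts the resulting benzylic cation.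
4. 17 comes from Rh-carbene transfer of diazoacetate 16 to enantioenriched 1,3-diarylallene 8 (aldehyde 2 + alkyne 3, asymmetric alkynylation, Myers allene synthesis); 16 and 18 both come from lactate 14 (aryl Grignard + (R)-glycidate).
5. Ring order: benzodioxoles (purchased), then cyclopropane (step 9), then cyclopropane opened and dihydronaphthalene carbocycle closed (step 11).

Key step: step 11

Assumption (stereochemical remark): in 17 only the ester-bearing ring carbon matters, because the aryl-bearing ring carbon and the alkene geometry are erased in step 11; 17 is drawn as the isomer expected from step 9.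

**Step 1**
Reactants: 1 2,2-dimethyl-1,3-benzodioxole-5-carbaldehyde
Product: 2 6-bromo-2,2-dimethyl-1,3-benzodioxole-5-carbaldehyde
Conditions: Br2, NaOAc, AcOH, rt
Reagents that add atoms: bromine, BrBr
Why: Electrophilic aromatic bromination goes to C6 (para to a ring oxygen, meta to the formyl group, as with piperonal), and NaOAc buffers HBr so the ketal survives.

**Step 2**
Reactants: 1 2,2-dimethyl-1,3-benzodioxole-5-carbaldehyde
Product: 3 5-ethynyl-2,2-dimethyl-1,3-benzodioxole
Conditions: dimethyl (1-diazo-2-oxopropyl)phosphonate, K2CO3, MeOH, rt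
Reagents that add atoms: dimethyl (1-diazo-2-oxopropyl)phosphonate, COP(=O)(OC)C(=[N+]=[N-])C(C)=O
Why: Seyferth–Gilbert homologation (Ohira–Bestmann variant) converts the aryl aldehyde into the terminal alkyne under carbonate conditions that the ketal tolerates.

**Step 3**
Reactants: 2 6-bromo-2,2-dimethyl-1,3-benzodioxole-5-carbaldehyde, 3 5-ethynyl-2,2-dimethyl-1,3-benzodioxole (excess, recoverable)
Product: 5 (R)-1-(6-bromo-2,2-dimethyl-1,3-benzodioxol-5-yl)-3-(2,2-dimethyl-1,3-benzodioxol-5-yl)prop-2-yn-1-ol, via methylzinc acetylide 4 (not isolated)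
Conditions: Me2Zn, ProPhenol (20 mol %, the antipode that gives the R carbinol), Ph3P=O (cat.), PhMe, 4 °C; aq. NH4Cl
Reagents that add atoms: none
Why: Catalytic asymmetric zinc-acetylide addition to an aryl aldehyde (dinuclear zinc–ProPhenol catalysis) sets the carbinol centre by ligand control (sense to be confirmed by Mosher ester analysis); this centre is the source of the core stereochemistry.

**Step 4**
Reactants: 5 (R)-propargylic alcohol
Product: 8 (aS)-1-(6-bromo-2,2-dimethyl-1,3-benzodioxol-5-yl)-3-(2,2-dimethyl-1,3-benzodioxol-5-yl)propa-1,2-diene, via (S)-N-propargyl-N-(2-nitrobenzenesulfonyl)hydrazine 6 (not isolated), via (S)-propargylic diazene 7 (not isolated)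
Conditions: 2-nitrobenzenesulfonylhydrazide, PPh3, DEAD, THF, −15 °C → rt, dark
Reagents that add atoms: none
Why: Myers allene synthesis: Mitsunobu displacement with inversion, loss of sulfinic acid and suprafacial retro-ene loss of N2 from the diazene deliver H anti to the original C–O bond, so the (R) centre becomes the (aS) axis.

**Step 5**
Reactants: 9 5-bromo-2,2-dimethyl-1,3-benzodioxole, 10 methyl (R)-oxirane-2-carboxylate
Product: 12 methyl (R)-3-(2,2-dimethyl-1,3-benzodioxol-5-yl)-2-hydroxypropanoate, via (2,2-dimethyl-1,3-benzodioxol-5-yl)magnesium bromide 11 (not isolated)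
Conditions: Mg, THF; then CuI (10 mol %), 10, THF, −45 → −20 °C; aq. NH4Cl
Reagents that add atoms: none
Why: Copper-catalysed SN2 opening of the glycidate at the unsubstituted C3 by the aryl Grignard reagent leaves C2 untouched, so the (R) configuration is retained.

**Step 6**
Reactants: 12 methyl (R)-3-(2,2-dimethyl-1,3-benzodioxol-5-yl)-2-hydroxypropanoate
Product: 13 (R)-3-(2,2-dimethyl-1,3-benzodioxol-5-yl)-2-hydroxypropanoic acid
Conditions: LiOH·H2O, THF/H2O, 0 °C; then 1 M HCl to pH 3, 0 °C
Reagents that add atoms: lithium hydroxide (hydroxide oxygen ends in the CO2H), [Li+].[OH-]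
Why: Saponification of an unhindered methyl ester; the α-hydroxy centre should not epimerise under cold LiOH.

**Step 7**
Reactants: 13 (R)-3-(2,2-dimethyl-1,3-benzodioxol-5-yl)-2-hydroxypropanoic acid
Product: 14 tert-butyl (R)-3-(2,2-dimethyl-1,3-benzodioxol-5-yl)-2-hydroxypropanoate
Conditions: tert-butyl 2,2,2-trichloroacetimidate, CH2Cl2/cyclohexane, rt
Reagents that add atoms: tert-butyl 2,2,2-trichloroacetimidate, CC(C)(C)OC(=N)C(Cl)(Cl)Cl
Why: Trichloroacetimidate O-alkylation is self-catalysed by the carboxylic acid, so without a Lewis acid the secondary alcohol stays free.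

**Step 8**
Reactants: 14 tert-butyl (R)-3-(2,2-dimethyl-1,3-benzodioxol-5-yl)-2-hydroxypropanoate
Product: 16 tert-butyl (R)-2-(2-diazoacetoxy)-3-(2,2-dimethyl-1,3-benzodioxol-5-yl)propanoate, via bromoacetate 15 (not isolated)
Conditions: BrCH2COBr, NaHCO3, MeCN, 0 °C; filter, concentrate; then N,N'-ditosylhydrazine, DBU, THF, 0 °C
Reagents that add atoms: bromoacetyl bromide, BrCC(Br)=O; N,N'-ditosylhydrazine, Cc1ccc(cc1)S(=O)(=O)NNS(=O)(=O)c1ccc(C)cc1
Why: O-acylation followed by diazo formation (N-alkylation of the ditosylhydrazine and double sulfinate elimination) is the standard two-stage diazoacetate synthesis and does not touch the lactate centre.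

**Step 9**
Reactants: 8 (aS)-1,3-diarylallene (1.5 equiv), 16 diazoacetate
Product: 17 (R)-1-tert-butoxy-3-(2,2-dimethyl-1,3-benzodioxol-5-yl)-1-oxopropan-2-yl (1S,2R,E)-3-[(6-bromo-2,2-dimethyl-1,3-benzodioxol-5-yl)methylidene]-2-(2,2-dimethyl-1,3-benzodioxol-5-yl)cyclopropane-1-carboxylate
Conditions: Rh2(esp)2 (1 mol %), CH2Cl2, 0 °C, slow addition of 16, dark
Reagents that add atoms: none
Why: Rh(II)-carbene [2+1] cycloaddition to an allene (alkylidenecyclopropane synthesis) should take the more electron-rich, less hindered C=C next to the unbrominated aryl group, from the face anti to the bromoaryl group on the distal terminus (axis-to-centre transfer), with the bulky ester trans to the aryl group, which sets the ester-bearing carbon as S; minor isomers are removed by chromatography.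

**Step 10**
Reactants: 14 tert-butyl (R)-3-(2,2-dimethyl-1,3-benzodioxol-5-yl)-2-hydroxypropanoate
Product: 18 (R)-1-tert-butoxy-3-(2,2-dimethyl-1,3-benzodioxol-5-yl)-1-oxopropan-2-yl 1,3-dioxoisoindolin-2-yl oxalate
Conditions: (COCl)2, N-hydroxyphthalimide, THF, rt, evaporate; then 14, Et3N, DMAP (cat.), THF, −40 → 0 °C; used promptly
Reagents that add atoms: oxalyl chloride, O=C(Cl)C(Cl)=O; N-hydroxyphthalimide, O=C1N(O)C(=O)c2ccccc12
Why: DMAP-catalysed O-acylation of the secondary alcohol by the chlorooxalate half-ester of N-hydroxyphthalimide is the standard preparation of redox-active N-phthalimidoyl oxalates, with base present throughout to protect ketal and tert-butyl ester.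

**Step 11**
Reactants: 17 (arylmethylidene)cyclopropane, 18 N-phthalimidoyl oxalate (1.8 equiv)
Product: 19 bis[(R)-1-tert-butoxy-3-(2,2-dimethyl-1,3-benzodioxol-5-yl)-1-oxopropan-2-yl] (1R,2S)-5-bromo-1-(2,2-dimethyl-1,3-benzodioxol-5-yl)-7,8-(isopropylidenedioxy)-1,2-dihydronaphthalene-2,3-dicarboxylate
Conditions: fac-Ir(ppy)3 (1 mol %), CH2Cl2/MeCN (degassed, concentrated), blue LEDs, rt
Reagents that add atoms: none
Why: Proposed new method: Photoexcited fac-Ir(ppy)3 reduces the N-acyloxyphthalimide of 18, which fragments to phthalimide anion, CO2 and the alkoxycarbonyl radical; this σ-radical adds to the ring sp2 carbon of the exocyclic alkene of 17 (the only regiochemistry that gives a benzylic radical and turns the strained methylenecyclopropane carbon into sp3), forming the C3–C(=O) bond. The α-aryl cyclopropylcarbinyl radical opens by scission of the ring bond to the aryl-bearing carbon (a 3,4-dioxybenzyl radical, better stabilised than the alternative α-ester radical, so the ester-bearing carbon keeps its S configuration), creating the C3=C4 alkene and placing the radical at C1, where Ir(IV) oxidises it to the cation (radical–polar crossover that closes the photocatalytic cycle). The cation closes the carbocycle by a six-membered Friedel–Crafts alkylation (6-endo with respect to the styrenyl C4a=C8a unit) at C4 of the bromobenzodioxole, the only free ortho position because the para-to-oxygen site carries Br, and phthalimide anion takes the proton. The new stereocentre C1 is controlled by the adjacent C2 centre: the aryl group enters anti to the C2 ester (trans, the kinetic and thermodynamic outcome of cationic closures to 1-aryl-1,2-dihydronaphthalene-2-carboxylates). The step needs radical addition before loss of a second CO2 (secondary alkoxycarbonyl radicals decarboxylate slowly, and 18 is used in excess at high concentration), ring opening towards the benzylic carbon, and the E alkene geometry required for closure, which should be reached because cyclopropylcarbinyl/homoallyl opening is reversible and only the E isomer is drained by cyclisation. Closest known reaction types: radical addition/ring-opening/cyclisation of arylmethylenecyclopropanes to 1,2-dihydronaphthalenes, and photoredox generation of alkoxycarbonyl radicals from N-phthalimidoyl oxalates.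

**Step 12**
Reactants: 19 5-bromo-dihydronaphthalene diester
Product: 20 bis[(R)-1-tert-butoxy-3-(2,2-dimethyl-1,3-benzodioxol-5-yl)-1-oxopropan-2-yl] (1R,2S)-1-(2,2-dimethyl-1,3-benzodioxol-5-yl)-7,8-(isopropylidenedioxy)-1,2-dihydronaphthalene-2,3-dicarboxylate
Conditions: Bu3SnH, AIBN (cat.), PhMe, 80 °C
Reagents that add atoms: none
Why: Radical-chain hydrodebromination; the C5 aryl radical has no cyclisation or hydrogen-transfer partner within reach, and the neutral conditions spare the epimerisable C2 centre and the conjugated alkene that hydrogenolysis would endanger.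

**Step 13**
Reactants: 20 protected dihydronaphthalene diester
Product: 21 (2R,2'R)-2,2'-{[(1R,2S)-1-(3,4-dihydroxyphenyl)-7,8-dihydroxy-1,2-dihydronaphthalene-2,3-dicarbonyl]bis(oxy)}bis[3-(3,4-dihydroxyphenyl)propanoic acid] (CNP0244800.2)
Conditions: TFA/H2O (9:1), anisole, 0 °C → rt, Ar; reversed-phase HPLC
Reagents that add atoms: none
Why: Acid-catalysed ketal hydrolysis and tert-butyl ester acidolysis remove all six protecting groups in one operation, while the two secondary-alkyl ester links, the conjugated alkene and all four stereocentres are inert to acid.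

**Compound list**
1 | 2,2-dimethyl-1,3-benzodioxole-5-carbaldehyde | O=Cc1ccc2OC(C)(C)Oc2c1 | starting material
2 | 6-bromo-2,2-dimethyl-1,3-benzodioxole-5-carbaldehyde | O=Cc1cc2OC(C)(C)Oc2cc1Br | intermediate
3 | 5-ethynyl-2,2-dimethyl-1,3-benzodioxole | C#Cc1ccc2OC(C)(C)Oc2c1 | intermediate
4 | methyl[(2,2-dimethyl-1,3-benzodioxol-5-yl)ethynyl]zinc | C[Zn]C#Cc1ccc2OC(C)(C)Oc2c1 | intermediate
5 | (R)-1-(6-bromo-2,2-dimethyl-1,3-benzodioxol-5-yl)-3-(2,2-dimethyl-1,3-benzodioxol-5-yl)prop-2-yn-1-ol | O[C@H](C#Cc1ccc2OC(C)(C)Oc2c1)c1cc2OC(C)(C)Oc2cc1Br | intermediate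
6 | N-[(1S)-1-(6-bromo-2,2-dimethyl-1,3-benzodioxol-5-yl)-3-(2,2-dimethyl-1,3-benzodioxol-5-yl)prop-2-yn-1-yl]-2-nitrobenzenesulfonohydrazide (alkylated on the sulfonamide nitrogen) | NN([C@@H](C#Cc1ccc2OC(C)(C)Oc2c1)c1cc2OC(C)(C)Oc2cc1Br)S(=O)(=O)c1ccccc1[N+](=O)[O-] | intermediate
7 | [(1S)-1-(6-bromo-2,2-dimethyl-1,3-benzodioxol-5-yl)-3-(2,2-dimethyl-1,3-benzodioxol-5-yl)prop-2-yn-1-yl]diazene | N=N[C@@H](C#Cc1ccc2OC(C)(C)Oc2c1)c1cc2OC(C)(C)Oc2cc1Br | intermediate
8 | (aS)-1-(6-bromo-2,2-dimethyl-1,3-benzodioxol-5-yl)-3-(2,2-dimethyl-1,3-benzodioxol-5-yl)propa-1,2-diene | [H]C(c1cc2OC(C)(C)Oc2cc1Br)=[C@]=C([H])c1ccc2OC(C)(C)Oc2c1 | intermediate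
9 | 5-bromo-2,2-dimethyl-1,3-benzodioxole | Brc1ccc2OC(C)(C)Oc2c1 | starting material
10 | methyl (R)-oxirane-2-carboxylate (methyl (R)-glycidate) | COC(=O)[C@H]1CO1 | starting material
11 | (2,2-dimethyl-1,3-benzodioxol-5-yl)magnesium bromide | Br[Mg]c1ccc2OC(C)(C)Oc2c1 | intermediate
12 | methyl (R)-3-(2,2-dimethyl-1,3-benzodioxol-5-yl)-2-hydroxypropanoate | COC(=O)[C@H](O)Cc1ccc2OC(C)(C)Oc2c1 | intermediate
13 | (R)-3-(2,2-dimethyl-1,3-benzodioxol-5-yl)-2-hydroxypropanoic acid | OC(=O)[C@H](O)Cc1ccc2OC(C)(C)Oc2c1 | intermediate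
14 | tert-butyl (R)-3-(2,2-dimethyl-1,3-benzodioxol-5-yl)-2-hydroxypropanoate | CC(C)(C)OC(=O)[C@H](O)Cc1ccc2OC(C)(C)Oc2c1 | intermediate
15 | tert-butyl (R)-2-(2-bromoacetoxy)-3-(2,2-dimethyl-1,3-benzodioxol-5-yl)propanoate | CC(C)(C)OC(=O)[C@H](OC(=O)CBr)Cc1ccc2OC(C)(C)Oc2c1 | intermediate
16 | tert-butyl (R)-2-(2-diazoacetoxy)-3-(2,2-dimethyl-1,3-benzodioxol-5-yl)propanoate | CC(C)(C)OC(=O)[C@H](OC(=O)C=[N+]=[N-])Cc1ccc2OC(C)(C)Oc2c1 | intermediate
17 | (R)-1-tert-butoxy-3-(2,2-dimethyl-1,3-benzodioxol-5-yl)-1-oxopropan-2-yl (1S,2R,E)-3-[(6-bromo-2,2-dimethyl-1,3-benzodioxol-5-yl)methylidene]-2-(2,2-dimethyl-1,3-benzodioxol-5-yl)cyclopropane-1-carboxylate (ester and aryl trans) | CC(C)(C)OC(=O)[C@H](OC(=O)[C@H]1[C@H](c2ccc3OC(C)(C)Oc3c2)/C1=C\c1cc2OC(C)(C)Oc2cc1Br)Cc1ccc2OC(C)(C)Oc2c1 | intermediate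
18 | (R)-1-tert-butoxy-3-(2,2-dimethyl-1,3-benzodioxol-5-yl)-1-oxopropan-2-yl 1,3-dioxoisoindolin-2-yl oxalate | CC(C)(C)OC(=O)[C@H](OC(=O)C(=O)ON1C(=O)c2ccccc2C1=O)Cc1ccc2OC(C)(C)Oc2c1 | intermediate
19 | bis[(R)-1-tert-butoxy-3-(2,2-dimethyl-1,3-benzodioxol-5-yl)-1-oxopropan-2-yl] (1R,2S)-5-bromo-1-(2,2-dimethyl-1,3-benzodioxol-5-yl)-7,8-(isopropylidenedioxy)-1,2-dihydronaphthalene-2,3-dicarboxylate (1,2-trans) | O=C(O[C@H](Cc1ccc2OC(C)(C)Oc2c1)C(=O)OC(C)(C)C)C1=Cc2c(Br)cc3OC(C)(C)Oc3c2[C@@H](c2ccc3OC(C)(C)Oc3c2)[C@@H]1C(=O)O[C@H](Cc1ccc2OC(C)(C)Oc2c1)C(=O)OC(C)(C)C | intermediate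
20 | bis[(R)-1-tert-butoxy-3-(2,2-dimethyl-1,3-benzodioxol-5-yl)-1-oxopropan-2-yl] (1R,2S)-1-(2,2-dimethyl-1,3-benzodioxol-5-yl)-7,8-(isopropylidenedioxy)-1,2-dihydronaphthalene-2,3-dicarboxylate | O=C(O[C@H](Cc1ccc2OC(C)(C)Oc2c1)C(=O)OC(C)(C)C)C1=Cc2ccc3OC(C)(C)Oc3c2[C@@H](c2ccc3OC(C)(C)Oc3c2)[C@@H]1C(=O)O[C@H](Cc1ccc2OC(C)(C)Oc2c1)C(=O)OC(C)(C)C | intermediate
21 | (2R,2'R)-2,2'-{[(1R,2S)-1-(3,4-dihydroxyphenyl)-7,8-dihydroxy-1,2-dihydronaphthalene-2,3-dicarbonyl]bis(oxy)}bis[3-(3,4-dihydroxyphenyl)propanoic acid] | O=C(O[C@H](Cc1ccc(O)c(O)c1)C(=O)O)C1=Cc2ccc(O)c(O)c2[C@@H](c2ccc(O)c(O)c2)[C@@H]1C(=O)O[C@H](Cc1ccc(O)c(O)c1)C(=O)O | target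

**Totals and risks**
Total step count: 13. Longest linear sequence: 8 steps (5, 6, 7, 8, 9, 11, 12, 13).

Steps most likely to fail:

Step 11 (proposed new method). The alkoxycarbonyl radical may lose CO2 before it adds, the cyclopropane may open towards the ester-bearing carbon, or the benzylic cation may lose a proton instead of closing the ring, which would erase C2. Fallback, from 17 back to 19, with known reaction types: 17 is treated with N-iodosuccinimide in CH2Cl2/hexafluoroisopropanol at low temperature; iodonium attack at the ring sp2 carbon, cyclopropylcarbinyl-to-homoallyl opening to the same dioxybenzyl cation and Friedel–Crafts closure should give the 3-iodo-1,2-dihydronaphthalene-2-carboxylate F1. Palladium-catalysed alkoxycarbonylation of F1 with CO and alcohol 14 (Pd(OAc)2, Xantphos, Et3N, PhMe, 70 °C) then forms the same C3–C(=O) bond and returns to 19; the vinyl C–I bond should undergo oxidative addition before the aryl C–Br bond.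

Step 9. Carbene transfer may discriminate poorly between the two C=C bonds of the allene or between trans and cis delivery of the ester, which would cut the supply of the correct isomer. Fallback, from 8 back to 17: the chiral ester is decoupled from the carbene step. Cyclopropanation of 8 with commercial ethyl diazoacetate under a trans-selective Ru(II)- or Co(II)-porphyrin catalyst should give ethyl ester F2, purified from isomers at this simpler stage. Saponification (LiOH, THF/H2O) gives acid F3, and carbodiimide esterification (EDC, DMAP, CH2Cl2) with 14 gives 17.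

Step 4. Partial ionisation of the electron-rich benzylic–propargylic centre during the Mitsunobu stage would erode the centre-to-axis transfer. Fallback, from 5 back to 8: 5 is converted with methyl chloroformate/pyridine into methyl carbonate F4, which is reduced by an (NHC)CuH catalyst (IPrCuCl, NaOt-Bu, polymethylhydrosiloxane, PhMe). The expected anti-SN2' hydride delivery has the same stereochemical sense as the Mitsunobu/retro-ene sequence and so gives the same (aS)-allene 8.

**Further compounds**
F1 | step 11 | (R)-1-tert-butoxy-3-(2,2-dimethyl-1,3-benzodioxol-5-yl)-1-oxopropan-2-yl (1R,2R)-5-bromo-1-(2,2-dimethyl-1,3-benzodioxol-5-yl)-3-iodo-7,8-(isopropylidenedioxy)-1,2-dihydronaphthalene-2-carboxylate (same spatial arrangement as in 19; the C2 descriptor changes because of iodine) | IC1=Cc2c(Br)cc3OC(C)(C)Oc3c2[C@@H](c2ccc3OC(C)(C)Oc3c2)[C@@H]1C(=O)O[C@H](Cc1ccc2OC(C)(C)Oc2c1)C(=O)OC(C)(C)C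
F2 | step 9 | ethyl (1S,2R,E)-3-[(6-bromo-2,2-dimethyl-1,3-benzodioxol-5-yl)methylidene]-2-(2,2-dimethyl-1,3-benzodioxol-5-yl)cyclopropane-1-carboxylate | CCOC(=O)[C@H]1[C@H](c2ccc3OC(C)(C)Oc3c2)/C1=C\c1cc2OC(C)(C)Oc2cc1Br
F3 | step 9 | (1S,2R,E)-3-[(6-bromo-2,2-dimethyl-1,3-benzodioxol-5-yl)methylidene]-2-(2,2-dimethyl-1,3-benzodioxol-5-yl)cyclopropane-1-carboxylic acid | OC(=O)[C@H]1[C@H](c2ccc3OC(C)(C)Oc3c2)/C1=C\c1cc2OC(C)(C)Oc2cc1Br
F4 | step 4 | (R)-1-(6-bromo-2,2-dimethyl-1,3-benzodioxol-5-yl)-3-(2,2-dimethyl-1,3-benzodioxol-5-yl)prop-2-yn-1-yl methyl carbonate | COC(=O)O[C@H](C#Cc1ccc2OC(C)(C)Oc2c1)c1cc2OC(C)(C)Oc2cc1Br
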